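The readings stem from a simulated flask with made-up constants; noise was put on by code.

If a fixed amount of J is lost the moment it is charged, the ash flask, with a third of the J of the oak flask, is worse supplied than that fraction says. Two chemists dispute this.

| flask | L | J | time |
|---|---|---|---|
| oak | 0.300 M | 0.00300 M |  |
| birch | 0.900 M | 0.00300 M |  |
| cedar | 0.300 M | 0.00450 M |  |
| ash | 0.150 M | 9.90 × 10⁻⁴ M | 29 min |

| oak run: time / min | oak run: [E] / M | birch run: time / min | birch run: [E] / M | cedar run: time / min | cedar run: [E] / M |
|---|---|---|---|---|---|
| 1.2 | 0.0223 | 1.2 | 0.0173 | 1.2 | 0.0566 |
| 1.8 | 0.0340 | 1.8 | 0.0253 | 1.8 | 0.0749 |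
| 2.9 | 0.0489 | 2.9 | 0.0371 | 2.9 | 0.1173 |
| 4.6 | 0.0718 | 4.6 | 0.0597 | 4.6 | 0.1667 |
| 7.3 | 0.0997 | 7.3 | 0.0909 | 7.3 | 0.2186 |
| 12 | 0.1309 | 12 | 0.1319 | 12 | 0.2567 |
| 18 | 0.1524 | 18 | 0.1765 | 18 | 0.2712 |
| 29 | 0.1606 | 29 | 0.2298 | 29 | 0.2761 |

(readings scatter by 0.002 M)

- Overall: L -> E, with J as catalyst.
- Constant volume, constant temperature.
- A reading of a species includes what of it is bound.
- An order is taken over about fifteen percent of the charge, up and down.

- reaction order in [J] at the outset, round the charge of the oak run, defined at two percent of the L turned into E
- reaction order in [L] at the outset, round the charge of the oak run, defined at two percent of the L turned into E (one fixed amount of E, the same in the runs compared)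
- E in the ash run at 29 min, as a share of the L charged

The first chemist reckons with the charged J, called C. The rate goes as C squared, she says, so E in the cedar flask over E in the oak flask should be 2.25 early on. The reading at 2.9 min is 2.40, and she points out that the scatter on that ratio is about 0.0981.

The second chemist takes that reading at face value and reckons with working J, w = C − z. Here z, the blank, read as 2.67 × 10⁻⁴ M, is the amount of J lost on charging whatever the charge, in the usual term the J taken by a catalyst poison. The order in J is then 2C/(C − z), which is 2.20 at the oak charge. Squared, w in the ash flask over w in the oak flask is 0.0700, against 0.109 on charged J.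

On L they agree, since the oak and birch flasks hold equal J and z cancels between them. Suppose L binds J with constant K, so that the rate goes as L over the square of one plus KL. The readings at 2.9 min then give K = 3.26 /M and an order in L of 0.0115 at the oak charge.

The oak flask averages 0.0189 M/min over its first 1.8 min. Its last reading divided by that rate gives a life of the rate, not of J itself, of 8.50 min. If free J is what dies, life goes with one plus KL, so the ash flask gets 7.38 min, and 29 min is 3.93 such lives. The early rate of the ash flask should be 0.00117 M/min. Rate times life is my reckoning, 5.74% of the charge, whereas charged J in the same sum gives 8.92%.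

The forecast, on the first chemist's side, says 2.1 in J, 0.1 in L and 17% for the ash flask, more than my charged-J sum, reckoned “Over roughly 13 min of effective life”.

The ash flask gives 5.30%, less than the 8.92% on charged J, against the 5.74% on working J. At the oak charge the order in J is 2.3 and the order in L is −0.019.

    J + L ⇌ JL, settled at all times (3.650 /M)
    JL + J → E + 2 J (11100 /M/min)
    J → Ez (0.1008 /min)
    J + Wy → Ez

The J lost on charging is the part taken by Wy. Charged J comes nearer where z is a small part of C: z is 5.93% of the J in the cedar flask, less than the 26.9% in the ash flask. With that z, the order in J reckons at 2.13 for the cedar charge and 2.74 for the ash charge.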